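**Retrosynthetic overview**
1. Target 18 ⇒ MOM removal and Claisen–Schmidt condensation ⇒ methyl ketone 14 + 4-(methoxymethoxy)benzaldehyde 15.
2. 14 ⇒ cross-metathesis at the heptenyl C=C ⇒ propenyl arene 8 + (R)-homoallylic alcohol 13 (Heck, then Brown allylation).
3. 8 ⇒ key step: aromatic Claisen rearrangement of aryl allyl ether 6 through the dearomatised ring A dienone 7; the C–O stereocentre is relayed into the diarylmethine centre and the E-alkene is formed.
4. 6 ⇒ Mitsunobu inversion of phenol 5 with (R)-allylic alcohol 3 (4-acetoxystyrene + (R)-but-3-en-2-ol by cross-metathesis).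
5. Rings: none is built; all four benzene rings are bought, and ring A is only dearomatised transiently (7) and re-aromatised.

Assumption: the SMILES is read as S at the diarylmethine carbon (heptenyl C1) and R at the carbinol carbon (heptenyl C5); ring A is numbered C1' (acyl carbon) to C6' (methoxy carbon).

**Route**

Step 1
Reactants: 1 4-acetoxystyrene; 2 (2R)-but-3-en-2-ol
Product: 3 4-[(1E,3R)-3-hydroxybut-1-en-1-yl]phenyl acetate
Conditions: RuCl2(H2IMes)(=CH-C6H4-2-OiPr) (second-generation Hoveyda–Grubbs catalyst, 3 mol%), 1 (3 equiv), CH2Cl2, 40 °C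
Reagents that add atoms: none
Why: Olefin cross-metathesis of a fast-dimerising styrene with a secondary allylic alcohol is E-selective for steric reasons and does not touch the purchased (R) carbinol centre.

Step 2
Reactants: 4 1-(2,4-dihydroxy-6-methoxyphenyl)ethan-1-one
Product: 5 1-[2-hydroxy-6-methoxy-4-(methoxymethoxy)phenyl]ethan-1-one
Conditions: MOMCl (1.1 equiv), iPr2NEt, CH2Cl2, 0 °C to 25 °C
Reagents that add atoms: chloromethyl methyl ether (MOMCl), COCCl
Why: Williamson-type O-alkylation is selective because the 2'-hydroxyl is locked in a hydrogen bond to the acetyl group, so only the more acidic 4'-hydroxyl reacts.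

Step 3
Reactants: 5 1-[2-hydroxy-6-methoxy-4-(methoxymethoxy)phenyl]ethan-1-one; 3 4-[(1E,3R)-3-hydroxybut-1-en-1-yl]phenyl acetate
Product: 6 4-[(1E,3S)-3-[2-acetyl-3-methoxy-5-(methoxymethoxy)phenoxy]but-1-en-1-yl]phenyl acetate
Conditions: PPh3, DIAD, PhMe, 0 °C to 25 °C
Reagents that add atoms: none
Why: Mitsunobu etherification goes by SN2 displacement of the alkoxyphosphonium ion, so the (R) alcohol gives the (S) aryl ether with inversion; the acetoxy group makes the styrene a poor cation stabiliser and so limits SN1 and SN2' leakage.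

Step 4
Reactants: 6 4-[(1E,3S)-3-[2-acetyl-3-methoxy-5-(methoxymethoxy)phenoxy]but-1-en-1-yl]phenyl acetate
Product: 8 4-[(1S,2E)-1-[3-acetyl-2-hydroxy-4-methoxy-6-(methoxymethoxy)phenyl]but-2-en-1-yl]phenyl acetate, via ortho-dienone 7 (not isolated)
Conditions: Eu(fod)3 (10 mol%; fod = 6,6,7,7,8,8,8-heptafluoro-2,2-dimethyloctane-3,5-dionate), PhMe, 80 °C
Reagents that add atoms: none
Why: Aromatic Claisen rearrangement, accelerated by chelation of trivalent europium between the acetyl and ether oxygens: the suprafacial [3,3] shift through a chair with the methyl group pseudo-equatorial breaks the aromaticity of ring A (dienone 7), relays the (S) C–O centre into the (S) diarylmethine centre and creates the E-alkene, then enolisation restores the arene; C1' is blocked by the acetyl group, so only C3' can accept the allyl terminus.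

Step 5
Reactants: 9 4-iodophenyl acetate; 10 prop-2-en-1-ol
Product: 11 4-(3-oxopropyl)phenyl acetate
Conditions: Pd(OAc)2 (2 mol%), Bu4NCl, NaHCO3, DMF, 45 °C
Reagents that add atoms: none
Why: Heck reaction under Jeffery conditions: insertion places the aryl group on the terminal carbon and β-hydride elimination towards the carbinol carbon gives an enol that tautomerises to the aldehyde.

Step 6
Reactants: 11 4-(3-oxopropyl)phenyl acetate
Product: 13 4-[(3R)-3-hydroxyhex-5-en-1-yl]phenol, via borinate ester 12 (not isolated)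
Conditions: (−)-Ipc2BOMe (from (+)-α-pinene), allylMgBr, Et2O, 0 °C to 25 °C; then 11, −78 °C; then NaOH (3 M aq.), H2O2 (30%), 25 °C
Reagents that add atoms: allylmagnesium bromide (allylMgBr), C=CC[Mg]Br
Why: Brown asymmetric allylboration through a closed chair transition state, in which the (+)-α-pinene-derived isopinocampheyl groups direct the allyl group to the aldehyde face that gives the (R) homoallylic alcohol (as with other unbranched aldehydes); the alkaline peroxide work-up cleaves the borinate and saponifies the aryl acetate.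

Step 7
Reactants: 8 4-[(1S,2E)-1-[3-acetyl-2-hydroxy-4-methoxy-6-(methoxymethoxy)phenyl]but-2-en-1-yl]phenyl acetate; 13 4-[(3R)-3-hydroxyhex-5-en-1-yl]phenol
Product: 14 4-[(1S,2E,5R)-1-[3-acetyl-2-hydroxy-4-methoxy-6-(methoxymethoxy)phenyl]-5-hydroxy-7-(4-hydroxyphenyl)hept-2-en-1-yl]phenyl acetate
Conditions: RuCl2(H2IMes)(=CH-C6H4-2-OiPr) (second-generation Hoveyda–Grubbs catalyst, 10 mol%), 13 (3 equiv), 1,4-benzoquinone (20 mol%), CH2Cl2, 40 °C
Reagents that add atoms: none
Why: Olefin cross-metathesis with loss of propene joins the two fragments, the bulky diarylmethine group enforces the E geometry, benzoquinone suppresses hydride-mediated alkene migration, and neither stereocentre takes part.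

Step 8
Reactants: 14 4-[(1S,2E,5R)-1-[3-acetyl-2-hydroxy-4-methoxy-6-(methoxymethoxy)phenyl]-5-hydroxy-7-(4-hydroxyphenyl)hept-2-en-1-yl]phenyl acetate; 15 4-(methoxymethoxy)benzaldehyde
Product: 17 (2E)-1-[2-hydroxy-3-[(1S,2E,5R)-5-hydroxy-1,7-bis(4-hydroxyphenyl)hept-2-en-1-yl]-6-methoxy-4-(methoxymethoxy)phenyl]-3-[4-(methoxymethoxy)phenyl]prop-2-en-1-one, via deacetylated ketone 16 (not isolated)
Conditions: KOH (50% aq., excess), 15 (3 equiv), EtOH, 0 °C to 25 °C; then HCl (1 M aq.), 0 °C, to pH 5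
Reagents that add atoms: none
Why: Claisen–Schmidt condensation (aldol addition, then E1cB dehydration) gives the E-enone; KOH first cleaves the aryl acetate, the MOM ethers keep the para-oxygens of ketone and aldehyde from becoming deactivating phenoxides, and the electron-rich diarylmethine C–H is not acidic enough to epimerise.

Step 9
Reactants: 17 (2E)-1-[2-hydroxy-3-[(1S,2E,5R)-5-hydroxy-1,7-bis(4-hydroxyphenyl)hept-2-en-1-yl]-6-methoxy-4-(methoxymethoxy)phenyl]-3-[4-(methoxymethoxy)phenyl]prop-2-en-1-one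
Product: 18 (2E)-1-[2,4-dihydroxy-3-[(1S,2E,5R)-5-hydroxy-1,7-bis(4-hydroxyphenyl)hept-2-en-1-yl]-6-methoxyphenyl]-3-(4-hydroxyphenyl)prop-2-en-1-one
Conditions: HCl (3 M aq.), MeOH, 25 °C
Reagents that add atoms: none
Why: Acid-catalysed transacetalisation removes both MOM groups as dimethoxymethane at room temperature, which is mild enough to avoid chalcone-to-flavanone cyclisation and addition of the phenols to the isolated alkene.

**Compound list**

1 | 4-acetoxystyrene (4-ethenylphenyl acetate) | CC(=O)Oc1ccc(C=C)cc1 | starting material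
2 | (2R)-but-3-en-2-ol | C[C@@H](O)C=C | starting material
3 | 4-[(1E,3R)-3-hydroxybut-1-en-1-yl]phenyl acetate | C[C@@H](O)/C=C/c1ccc(OC(C)=O)cc1 | intermediate
4 | 1-(2,4-dihydroxy-6-methoxyphenyl)ethan-1-one | CC(=O)c1c(O)cc(O)cc1OC | starting material
5 | 1-[2-hydroxy-6-methoxy-4-(methoxymethoxy)phenyl]ethan-1-one | CC(=O)c1c(O)cc(OCOC)cc1OC | intermediate
6 | 4-[(1E,3S)-3-[2-acetyl-3-methoxy-5-(methoxymethoxy)phenoxy]but-1-en-1-yl]phenyl acetate | C[C@H](Oc1cc(OCOC)cc(OC)c1C(C)=O)/C=C/c1ccc(OC(C)=O)cc1 | intermediate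
7 | ortho-dienone, not isolated: 4-[(1R,2E)-1-[(1R)-3-acetyl-4-methoxy-6-(methoxymethoxy)-2-oxocyclohexa-3,5-dien-1-yl]but-2-en-1-yl]phenyl acetate | CC(=O)C1=C(OC)C=C(OCOC)[C@@H]([C@@H](/C=C/C)c2ccc(OC(C)=O)cc2)C1=O | intermediate
8 | 4-[(1S,2E)-1-[3-acetyl-2-hydroxy-4-methoxy-6-(methoxymethoxy)phenyl]but-2-en-1-yl]phenyl acetate | CC(=O)c1c(O)c([C@@H](/C=C/C)c2ccc(OC(C)=O)cc2)c(OCOC)cc1OC | intermediate
9 | 4-iodophenyl acetate | CC(=O)Oc1ccc(I)cc1 | starting material
10 | prop-2-en-1-ol (allyl alcohol) | C=CCO | starting material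
11 | 4-(3-oxopropyl)phenyl acetate | CC(=O)Oc1ccc(CCC=O)cc1 | intermediate
12 | borinate ester, not isolated: 4-[(3R)-3-[bis(isopinocampheyl)boranyloxy]hex-5-en-1-yl]phenyl acetate | C=CC[C@H](OB([C@@H]1C[C@@H]2C[C@H]([C@H]1C)C2(C)C)[C@@H]1C[C@@H]2C[C@H]([C@H]1C)C2(C)C)CCc1ccc(OC(C)=O)cc1 | intermediate
13 | 4-[(3R)-3-hydroxyhex-5-en-1-yl]phenol | C=CC[C@H](O)CCc1ccc(O)cc1 | intermediate
14 | 4-[(1S,2E,5R)-1-[3-acetyl-2-hydroxy-4-methoxy-6-(methoxymethoxy)phenyl]-5-hydroxy-7-(4-hydroxyphenyl)hept-2-en-1-yl]phenyl acetate | CC(=O)c1c(O)c([C@@H](/C=C/C[C@H](O)CCc2ccc(O)cc2)c2ccc(OC(C)=O)cc2)c(OCOC)cc1OC | intermediate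
15 | 4-(methoxymethoxy)benzaldehyde | COCOc1ccc(C=O)cc1 | starting material
16 | deacetylated ketone, not isolated: 1-[2-hydroxy-3-[(1S,2E,5R)-5-hydroxy-1,7-bis(4-hydroxyphenyl)hept-2-en-1-yl]-6-methoxy-4-(methoxymethoxy)phenyl]ethan-1-one | CC(=O)c1c(O)c([C@@H](/C=C/C[C@H](O)CCc2ccc(O)cc2)c2ccc(O)cc2)c(OCOC)cc1OC | intermediate
17 | (2E)-1-[2-hydroxy-3-[(1S,2E,5R)-5-hydroxy-1,7-bis(4-hydroxyphenyl)hept-2-en-1-yl]-6-methoxy-4-(methoxymethoxy)phenyl]-3-[4-(methoxymethoxy)phenyl]prop-2-en-1-one | COCOc1ccc(/C=C/C(=O)c2c(O)c([C@@H](/C=C/C[C@H](O)CCc3ccc(O)cc3)c3ccc(O)cc3)c(OCOC)cc2OC)cc1 | intermediate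
18 | (2E)-1-[2,4-dihydroxy-3-[(1S,2E,5R)-5-hydroxy-1,7-bis(4-hydroxyphenyl)hept-2-en-1-yl]-6-methoxyphenyl]-3-(4-hydroxyphenyl)prop-2-en-1-one | COc1cc(O)c([C@@H](/C=C/C[C@H](O)CCc2ccc(O)cc2)c2ccc(O)cc2)c(O)c1C(=O)/C=C/c1ccc(O)cc1 | target

**Step count**

Total steps: 9. Longest linear sequence: 6 (steps 1, 3, 4, 7, 8, 9).

**Three steps most likely to fail**

Step 4 (Claisen rearrangement of 6). The cinnamyl-type ether can ionise under the Lewis acid, which would erode the chirality transfer or give the [1,3] product. Dienone 7 can also undergo a Cope shift to C5' before it enolises. The fallback sets out from 3 and 5 and comes back at 16. It drops the O-to-C shift and forms the C3'–C bond intermolecularly. Compound 3 is deacetylated (K2CO3, MeOH) to 4-[(1E,3R)-3-hydroxybut-1-en-1-yl]phenol F4. A chiral phosphoric acid (TRIP, 3,3'-bis(2,4,6-triisopropylphenyl)-1,1'-binaphthyl-2,2'-diyl hydrogen phosphate, 5 mol%, PhMe, 0 °C) dehydrates F4 in the flask to the vinylogous para-quinone methide 4-[(2E)-but-2-en-1-ylidene]cyclohexa-2,5-dien-1-one F5. Phenol 5 adds to F5 through C3', ortho to its free hydroxyl, in a 1,6-addition; the acid enantiomer that gives the S centre is found by screening. The product is 1-[2-hydroxy-3-[(1S,2E)-1-(4-hydroxyphenyl)but-2-en-1-yl]-6-methoxy-4-(methoxymethoxy)phenyl]ethan-1-one F6. Cross-metathesis of F6 with 13 under the step 7 conditions gives 16, here isolated, which goes into the condensation of step 8.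

Step 3 (Mitsunobu reaction at the hydrogen-bonded 2'-hydroxyl of 5 with a secondary allylic alcohol). The chelated phenol may be too sluggish, leaving elimination or SN2' products. The fallback sets out from 4 and 3 and comes back at 8. Unprotected 4 is coupled with 3 at its acidic, non-chelated 4'-hydroxyl (PPh3, DIAD, THF) to give 4-[(1E,3S)-3-(4-acetyl-3-hydroxy-5-methoxyphenoxy)but-1-en-1-yl]phenyl acetate F1. Thermal Claisen rearrangement (PhNEt2, 150 °C) then passes through the dienone 4-[(1R,2E)-1-[(1R)-3-acetyl-2-hydroxy-4-methoxy-6-oxocyclohexa-2,4-dien-1-yl]but-2-en-1-yl]phenyl acetate F2 to 4-[(1S,2E)-1-(3-acetyl-2,6-dihydroxy-4-methoxyphenyl)but-2-en-1-yl]phenyl acetate F3. Here the preference for C3' over C5' rests only on bond fixation by the chelate ring and is not secured by a blocking group, so any C5' isomer has to be removed by chromatography. MOMCl and iPr2NEt on the non-chelated hydroxyl of F3 then give 8.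

Step 7 (cross-metathesis of the hindered internal propenyl group of 8). The alkene sits next to a diarylmethine carbon with two ortho substituents and may react too slowly. The fallback sets out from 8 and comes back at 14. Ethenolysis of 8 (ethylene 1 atm, RuCl2(H2IMes)(=CH-C6H4-2-OiPr), CH2Cl2, 40 °C) first trims the propenyl group to the terminal alkene 4-[(1S)-1-[3-acetyl-2-hydroxy-4-methoxy-6-(methoxymethoxy)phenyl]prop-2-en-1-yl]phenyl acetate F7. This monosubstituted olefin is then cross-metathesised with 13 in a separate operation to give 14.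

**Further compounds**

F1 | step 3 | 4-[(1E,3S)-3-(4-acetyl-3-hydroxy-5-methoxyphenoxy)but-1-en-1-yl]phenyl acetate | C[C@H](Oc1cc(O)c(C(C)=O)c(OC)c1)/C=C/c1ccc(OC(C)=O)cc1
F2 | step 3 | 4-[(1R,2E)-1-[(1R)-3-acetyl-2-hydroxy-4-methoxy-6-oxocyclohexa-2,4-dien-1-yl]but-2-en-1-yl]phenyl acetate | CC(=O)C1=C(O)[C@@H]([C@@H](/C=C/C)c2ccc(OC(C)=O)cc2)C(=O)C=C1OC
F3 | step 3 | 4-[(1S,2E)-1-(3-acetyl-2,6-dihydroxy-4-methoxyphenyl)but-2-en-1-yl]phenyl acetate | CC(=O)c1c(O)c([C@@H](/C=C/C)c2ccc(OC(C)=O)cc2)c(O)cc1OC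
F4 | step 4 | 4-[(1E,3R)-3-hydroxybut-1-en-1-yl]phenol | C[C@@H](O)/C=C/c1ccc(O)cc1
F5 | step 4 | 4-[(2E)-but-2-en-1-ylidene]cyclohexa-2,5-dien-1-one | C/C=C/C=C1C=CC(=O)C=C1
F6 | step 4 | 1-[2-hydroxy-3-[(1S,2E)-1-(4-hydroxyphenyl)but-2-en-1-yl]-6-methoxy-4-(methoxymethoxy)phenyl]ethan-1-one | CC(=O)c1c(O)c([C@@H](/C=C/C)c2ccc(O)cc2)c(OCOC)cc1OC
F7 | step 7 | 4-[(1S)-1-[3-acetyl-2-hydroxy-4-methoxy-6-(methoxymethoxy)phenyl]prop-2-en-1-yl]phenyl acetate | CC(=O)c1c(O)c([C@@H](C=C)c2ccc(OC(C)=O)cc2)c(OCOC)cc1OC
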